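## Retrosynthetic overview

- The 4‑hydroxybenzoate is attached last to the C4 hydroxyl; the C4 carbinol and the trans ring fusion (H‑3a) are traced to a C4 ketone, and this to a C3a=C4 silyl enol ether.
- Key disconnection C8–C8a: with C4 at the enol level the seven‑membered ring is a cyclohepta‑1,4‑diene (C3a=C4 and C6=C7 on either side of the C5 methylene, the sp3 bond C8–C8a opposite). This is the product pattern of a cis‑divinylcyclopropane rearrangement, and the C1 oxygen next to C8a serves as the steering group.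
- Precursor: a cyclopentene carrying on its sp2 carbon a 1‑silyloxy‑2‑methyl‑2‑vinylcyclopropane (three‑membered ring C4–C5–C6), made by Simmons–Smith methylenation of a silyl dienol ether. The dienyl ketone comes from a 2‑bromocyclopentenol by formylation, crotylation and oxidation.
- Cyclopentene: (R)‑4‑silyloxycyclopent‑2‑enone, β‑methylated, α‑brominated, then isopropyl added anti to the silyloxy group (cis‑1,3‑dioxygen pattern).
- Ring order: five‑membered ring (from the starting material), temporary cyclopropane (step 9), seven‑membered ring closed last (step 10).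

Key step: step 10

Remark: bicyclic compounds carry the azulene numbering of the target (C1 and C3 carbinol carbons, C3a/C8a ring fusion, C4 the ester carbon, C6=C7 the alkene); the side‑chain stereocentres of 9 and 10 are formed as mixtures because step 8 erases them.

## Route

Step 1
Reactants: 1 (R)-4-((tert-butyldimethylsilyl)oxy)cyclopent-2-en-1-one
Product: 2 (3R,4R)-4-((tert-butyldimethylsilyl)oxy)-3-methyl-1-((trimethylsilyl)oxy)cyclopent-1-ene
Conditions: MeMgBr, CuBr·SMe2 (5 mol %), TMSCl, DMPU, THF, −78 °C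
Reagents that add atoms: methylmagnesium bromide C[Mg]Br; chlorotrimethylsilane C[Si](C)(C)Cl
Why: Copper‑catalysed conjugate addition of the Grignard reagent with in situ silylation should add methyl to C3 anti to the C4 silyloxy group and trap the enolate regiospecifically before it can equilibrate and expel that group.

Step 2
Reactants: 2 (3R,4R)-4-((tert-butyldimethylsilyl)oxy)-3-methyl-1-((trimethylsilyl)oxy)cyclopent-1-ene
Product: 3 (R)-4-((tert-butyldimethylsilyl)oxy)-3-methylcyclopent-2-en-1-one
Conditions: Pd(OAc)2 (10 mol %), O2 (1 atm), DMSO, rt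
Reagents that add atoms: none
Why: Saegusa–Ito dehydrosilylation should re‑form the enone between C2 and C3, removing the temporary stereocentre of step 1 and leaving C4 untouched.

Step 3
Reactants: 3 (R)-4-((tert-butyldimethylsilyl)oxy)-3-methylcyclopent-2-en-1-one
Product: 5 (R)-2-bromo-4-((tert-butyldimethylsilyl)oxy)-3-methylcyclopent-2-en-1-one, via trans-dibromide 4 (not isolated)
Conditions: Br2, CH2Cl2, −78 → 0 °C; then Et3N, 0 °C
Reagents that add atoms: bromine BrBr
Why: α‑Bromination of an enone by bromine addition and E1cB loss of HBr should place bromine on C2, the amine removing the acid before it can touch the silyl ether.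

Step 4
Reactants: 5 (R)-2-bromo-4-((tert-butyldimethylsilyl)oxy)-3-methylcyclopent-2-en-1-one
Product: 6 (1R,4R)-2-bromo-4-((tert-butyldimethylsilyl)oxy)-1-isopropyl-3-methylcyclopent-2-en-1-ol
Conditions: i-PrMgCl, CeCl3 (anhydrous), THF, −78 °C; aq. NH4Cl
Reagents that add atoms: isopropylmagnesium chloride CC(C)[Mg]Cl
Why: The organocerium reagent (i-PrCeCl2) should add 1,2 to the ketone without reduction, enolisation or bromine–magnesium exchange, on the face anti to the C4 silyloxy group, which sets the tertiary carbinol with its hydroxyl cis to that oxygen.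

Step 5
Reactants: 6 (1R,4R)-2-bromo-4-((tert-butyldimethylsilyl)oxy)-1-isopropyl-3-methylcyclopent-2-en-1-ol
Product: 8 (3R,5R)-3-((tert-butyldimethylsilyl)oxy)-5-hydroxy-5-isopropyl-2-methylcyclopent-1-ene-1-carbaldehyde, via dilithio alkoxide 7 (not isolated)
Conditions: t-BuLi (3.1 equiv), Et2O/THF, −78 °C; then DMF, −78 → 0 °C; aq. NH4Cl
Reagents that add atoms: N,N-dimethylformamide CN(C)C=O
Why: Deprotonation of the hydroxyl, bromine–lithium exchange to the β‑oxido vinyllithium and formylation with DMF should give the hydroxy enal without touching a stereocentre.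

Step 6
Reactants: 8 (3R,5R)-3-((tert-butyldimethylsilyl)oxy)-5-hydroxy-5-isopropyl-2-methylcyclopent-1-ene-1-carbaldehyde
Product: 9 (1R,4R)-4-((tert-butyldimethylsilyl)oxy)-2-(1-hydroxy-2-methylbut-3-en-1-yl)-1-isopropyl-3-methylcyclopent-2-en-1-ol (side-chain diastereomers)
Conditions: but-2-enylmagnesium chloride (CH3CH=CHCH2MgCl, 2.5 equiv), THF, −78 °C; aq. NH4Cl
Reagents that add atoms: but-2-enylmagnesium chloride CC=CC[Mg]Cl
Why: Crotyl Grignard reagents add to aldehydes through their γ‑carbon (allylic transposition, six‑membered transition state) and should give the branched 2‑methylbut‑3‑enyl carbinol, whose two new stereocentres need no control because steps 7 and 8 erase them.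

Step 7
Reactants: 9 (1R,4R)-4-((tert-butyldimethylsilyl)oxy)-2-(1-hydroxy-2-methylbut-3-en-1-yl)-1-isopropyl-3-methylcyclopent-2-en-1-ol
Product: 10 1-((3R,5R)-3-((tert-butyldimethylsilyl)oxy)-5-hydroxy-5-isopropyl-2-methylcyclopent-1-en-1-yl)-2-methylbut-3-en-1-one (epimers at C2 of the butenone)
Conditions: Dess–Martin periodinane, NaHCO3, CH2Cl2, 0 °C
Reagents that add atoms: none
Why: Dess–Martin oxidation should convert the secondary allylic alcohol into the ketone while the tertiary alcohol is inert, and the buffer should keep the vinyl group out of conjugation.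

Step 8
Reactants: 10 1-((3R,5R)-3-((tert-butyldimethylsilyl)oxy)-5-hydroxy-5-isopropyl-2-methylcyclopent-1-en-1-yl)-2-methylbut-3-en-1-one
Product: 11 tert-butyl(((1R,4R)-4-isopropyl-2-methyl-3-((E)-2-methyl-1-((trimethylsilyl)oxy)buta-1,3-dien-1-yl)-4-((trimethylsilyl)oxy)cyclopent-2-en-1-yl)oxy)dimethylsilane
Conditions: TMSOTf (2.5 equiv), Et3N (4 equiv), CH2Cl2, −20 → 0 °C
Reagents that add atoms: trimethylsilyl trifluoromethanesulfonate C[Si](C)(C)OS(=O)(=O)C(F)(F)F
Why: Soft enolisation should silylate the tertiary alcohol and convert the ketone through its only α‑hydrogen into the silyl dienol ether, and allylic strain with the bulky cyclopentenyl group should place the α‑methyl trans to it (E isomer, cyclopentenyl cis to vinyl).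

Step 9
Reactants: 11 tert-butyl(((1R,4R)-4-isopropyl-2-methyl-3-((E)-2-methyl-1-((trimethylsilyl)oxy)buta-1,3-dien-1-yl)-4-((trimethylsilyl)oxy)cyclopent-2-en-1-yl)oxy)dimethylsilane
Product: 12 tert-butyl(((1R,4R)-4-isopropyl-2-methyl-3-((1S,2R)-2-methyl-1-((trimethylsilyl)oxy)-2-vinylcyclopropyl)-4-((trimethylsilyl)oxy)cyclopent-2-en-1-yl)oxy)dimethylsilane (cyclopentenyl cis to vinyl; the facial isomer of the cyclopropane is expected alongside)
Conditions: Et2Zn, CH2I2, CH2Cl2, −15 → 0 °C; pyridine, aq. NaHCO3 work-up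
Reagents that add atoms: diiodomethane ICI
Why: Simmons–Smith cyclopropanation (Furukawa reagent) is fastest at the most electron‑rich alkene, the silyl enol ether, and is stereospecific, so the cyclopentenyl and vinyl groups should end cis on the new three‑membered ring, and both facial isomers serve step 10.

Step 10
Reactants: 12 tert-butyl(((1R,4R)-4-isopropyl-2-methyl-3-((1S,2R)-2-methyl-1-((trimethylsilyl)oxy)-2-vinylcyclopropyl)-4-((trimethylsilyl)oxy)cyclopent-2-en-1-yl)oxy)dimethylsilane
Product: 13 tert-butyl(((1R,3R,8aR)-3-isopropyl-6,8a-dimethyl-3,4-bis((trimethylsilyl)oxy)-1,2,3,5,8,8a-hexahydroazulen-1-yl)oxy)dimethylsilane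
Conditions: o-xylene (degassed, 0.02 M), Et3N (trace), sealed tube, 150 °C
Reagents that add atoms: none
Why: Thermal [3,3]‑sigmatropic (Cope) rearrangement of the cis‑1,2‑dialkenylcyclopropane through the boat transition state, in which the cyclopropane bond C4–C6 breaks while the vinyl terminus C8 bonds to the methyl‑bearing cyclopentene carbon C8a; the closest known reaction type is the divinylcyclopropane–cycloheptadiene rearrangement of 1‑silyloxy‑2‑vinylcyclopropanes that carry a cycloalkenyl group. The seven‑membered ring, the only ring made in the step, is closed by this pericyclic expansion of the three‑membered ring, the new bond joining the two alkene termini. The one new stereocentre, quaternary C8a, is controlled by the neighbouring C1 silyloxy group: C8 should add to the cyclopentene face anti to it, which leaves the angular methyl cis to that oxygen as in the target. The cis isomer whose vinyl group lies over that face rearranges directly, and the other cis isomer (and any trans isomer) should reach it by reversible homolysis of the donor‑substituted C4–C6 bond at this temperature, so the mixture from step 9 converges. The step needs periselectivity over the homodienyl 1,5‑hydrogen shift and the vinylcyclopropane–cyclopentene rearrangement, which the cis geometry from steps 8 and 9 and the lack of a cis alkyl hydrogen beside the alkenyl group should secure. It delivers C4 as a silyl enol ether and the C6=C7 alkene exactly where the target has oxygen and the trisubstituted double bond.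

Step 11
Reactants: 13 tert-butyl(((1R,3R,8aR)-3-isopropyl-6,8a-dimethyl-3,4-bis((trimethylsilyl)oxy)-1,2,3,5,8,8a-hexahydroazulen-1-yl)oxy)dimethylsilane
Product: 14 (1R,3R,3aR,8aR)-1-((tert-butyldimethylsilyl)oxy)-3-hydroxy-3-isopropyl-6,8a-dimethyl-2,3,3a,5,8,8a-hexahydroazulen-4(1H)-one
Conditions: K2CO3, MeOH, 0 °C → rt
Reagents that add atoms: none
Why: Methanolysis of both trimethylsilyl ethers releases the ketone through its enolate, and the basic medium should equilibrate C3a to the trans ring fusion, in which C4 is trans to the isopropyl group and its carbonyl is hydrogen‑bonded to the cis tertiary hydroxyl.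

Step 12
Reactants: 14 (1R,3R,3aR,8aR)-1-((tert-butyldimethylsilyl)oxy)-3-hydroxy-3-isopropyl-6,8a-dimethyl-2,3,3a,5,8,8a-hexahydroazulen-4(1H)-one
Product: 15 (1R,3R,3aS,4S,8aR)-1-((tert-butyldimethylsilyl)oxy)-3-isopropyl-6,8a-dimethyl-1,2,3,3a,4,5,8,8a-octahydroazulene-3,4-diol
Conditions: Li, NH3 (l), THF, t-BuOH, −78 °C; then NH4Cl
Reagents that add atoms: none
Why: Dissolving‑metal reduction should give the more stable pseudo‑equatorial C4 alcohol (H‑4 anti to H‑3a), whereas hydride reagents would be turned to the other face by the 1,3‑related angular methyl.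

Step 13
Reactants: 16 4-((tert-butyldimethylsilyl)oxy)benzaldehyde
Product: 17 4-((tert-butyldimethylsilyl)oxy)benzoic acid
Conditions: NaClO2, NaH2PO4, 2-methyl-2-butene, t-BuOH/H2O, rt
Reagents that add atoms: sodium chlorite [Na+].[O-]Cl=O
Why: Pinnick oxidation converts the aldehyde into the acid under buffered conditions that an aryl silyl ether tolerates.

Step 14
Reactants: 15 (1R,3R,3aS,4S,8aR)-1-((tert-butyldimethylsilyl)oxy)-3-isopropyl-6,8a-dimethyl-1,2,3,3a,4,5,8,8a-octahydroazulene-3,4-diol; 17 4-((tert-butyldimethylsilyl)oxy)benzoic acid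
Product: 18 (1R,3R,3aS,4S,8aR)-1-((tert-butyldimethylsilyl)oxy)-3-hydroxy-3-isopropyl-6,8a-dimethyl-1,2,3,3a,4,5,8,8a-octahydroazulen-4-yl 4-((tert-butyldimethylsilyl)oxy)benzoate
Conditions: EDC·HCl, DMAP, CH2Cl2, rt
Reagents that add atoms: none
Why: Steglich esterification should acylate the only reactive hydroxyl, the secondary C4 alcohol, with retention at C4, because the tertiary C3 hydroxyl is too hindered and C1 is silylated.

Step 15
Reactants: 18 (1R,3R,3aS,4S,8aR)-1-((tert-butyldimethylsilyl)oxy)-3-hydroxy-3-isopropyl-6,8a-dimethyl-1,2,3,3a,4,5,8,8a-octahydroazulen-4-yl 4-((tert-butyldimethylsilyl)oxy)benzoate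
Product: 19 (1R,3R,3aS,4S,8aR)-1,3-dihydroxy-3-isopropyl-6,8a-dimethyl-1,2,3,3a,4,5,8,8a-octahydroazulen-4-yl 4-hydroxybenzoate
Conditions: HF·pyridine, pyridine, THF, 0 °C → rt
Reagents that add atoms: none
Why: Buffered fluoride cleavage of the aryl and the hindered secondary tert‑butyldimethylsilyl ethers should leave the benzoate, the tertiary alcohol and the alkene untouched.

## Compound list

1 | (R)-4-((tert-butyldimethylsilyl)oxy)cyclopent-2-en-1-one | O=C1C=C[C@H](O[Si](C)(C)C(C)(C)C)C1 | starting material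
2 | (3R,4R)-4-((tert-butyldimethylsilyl)oxy)-3-methyl-1-((trimethylsilyl)oxy)cyclopent-1-ene (methyl trans to the silyloxy group) | C[C@@H]1C=C(O[Si](C)(C)C)C[C@H]1O[Si](C)(C)C(C)(C)C | intermediate
3 | (R)-4-((tert-butyldimethylsilyl)oxy)-3-methylcyclopent-2-en-1-one | CC1=CC(=O)C[C@H]1O[Si](C)(C)C(C)(C)C | intermediate
4 | trans-2,3-dibromo-4-((tert-butyldimethylsilyl)oxy)-3-methylcyclopentan-1-one (expected major isomer drawn; not isolated) | C[C@]1(Br)[C@H](Br)C(=O)C[C@H]1O[Si](C)(C)C(C)(C)C | intermediate
5 | (R)-2-bromo-4-((tert-butyldimethylsilyl)oxy)-3-methylcyclopent-2-en-1-one | CC1=C(Br)C(=O)C[C@H]1O[Si](C)(C)C(C)(C)C | intermediate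
6 | (1R,4R)-2-bromo-4-((tert-butyldimethylsilyl)oxy)-1-isopropyl-3-methylcyclopent-2-en-1-ol (hydroxyl cis to the silyloxy group) | CC1=C(Br)[C@](O)(C(C)C)C[C@H]1O[Si](C)(C)C(C)(C)C | intermediate
7 | lithium (1R,4R)-4-((tert-butyldimethylsilyl)oxy)-1-isopropyl-2-lithio-3-methylcyclopent-2-en-1-olate (not isolated) | CC1=C([Li])[C@](O[Li])(C(C)C)C[C@H]1O[Si](C)(C)C(C)(C)C | intermediate
8 | (3R,5R)-3-((tert-butyldimethylsilyl)oxy)-5-hydroxy-5-isopropyl-2-methylcyclopent-1-ene-1-carbaldehyde | CC1=C(C=O)[C@](O)(C(C)C)C[C@H]1O[Si](C)(C)C(C)(C)C | intermediate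
9 | (1R,4R)-4-((tert-butyldimethylsilyl)oxy)-2-(1-hydroxy-2-methylbut-3-en-1-yl)-1-isopropyl-3-methylcyclopent-2-en-1-ol (side-chain centres as a mixture) | CC1=C(C(O)C(C)C=C)[C@](O)(C(C)C)C[C@H]1O[Si](C)(C)C(C)(C)C | intermediate
10 | 1-((3R,5R)-3-((tert-butyldimethylsilyl)oxy)-5-hydroxy-5-isopropyl-2-methylcyclopent-1-en-1-yl)-2-methylbut-3-en-1-one (C2 epimers) | CC1=C(C(=O)C(C)C=C)[C@](O)(C(C)C)C[C@H]1O[Si](C)(C)C(C)(C)C | intermediate
11 | tert-butyl(((1R,4R)-4-isopropyl-2-methyl-3-((E)-2-methyl-1-((trimethylsilyl)oxy)buta-1,3-dien-1-yl)-4-((trimethylsilyl)oxy)cyclopent-2-en-1-yl)oxy)dimethylsilane | CC1=C(/C(O[Si](C)(C)C)=C(C)\C=C)[C@](O[Si](C)(C)C)(C(C)C)C[C@H]1O[Si](C)(C)C(C)(C)C | intermediate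
12 | tert-butyl(((1R,4R)-4-isopropyl-2-methyl-3-((1S,2R)-2-methyl-1-((trimethylsilyl)oxy)-2-vinylcyclopropyl)-4-((trimethylsilyl)oxy)cyclopent-2-en-1-yl)oxy)dimethylsilane (cyclopentenyl cis to vinyl; the cis isomer drawn rearranges directly on the face anti to the C1 silyloxy group) | CC1=C([C@@]2(O[Si](C)(C)C)[C@@](C)(C=C)C2)[C@](O[Si](C)(C)C)(C(C)C)C[C@H]1O[Si](C)(C)C(C)(C)C | intermediate
13 | tert-butyl(((1R,3R,8aR)-3-isopropyl-6,8a-dimethyl-3,4-bis((trimethylsilyl)oxy)-1,2,3,5,8,8a-hexahydroazulen-1-yl)oxy)dimethylsilane | CC1=CC[C@@]2(C)[C@H](O[Si](C)(C)C(C)(C)C)C[C@@](O[Si](C)(C)C)(C(C)C)C2=C(O[Si](C)(C)C)C1 | intermediate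
14 | (1R,3R,3aR,8aR)-1-((tert-butyldimethylsilyl)oxy)-3-hydroxy-3-isopropyl-6,8a-dimethyl-2,3,3a,5,8,8a-hexahydroazulen-4(1H)-one (trans-fused) | CC1=CC[C@@]2(C)[C@H](O[Si](C)(C)C(C)(C)C)C[C@@](O)(C(C)C)[C@@H]2C(=O)C1 | intermediate
15 | (1R,3R,3aS,4S,8aR)-1-((tert-butyldimethylsilyl)oxy)-3-isopropyl-6,8a-dimethyl-1,2,3,3a,4,5,8,8a-octahydroazulene-3,4-diol | CC1=CC[C@@]2(C)[C@H](O[Si](C)(C)C(C)(C)C)C[C@@](O)(C(C)C)[C@@H]2[C@@H](O)C1 | intermediate
16 | 4-((tert-butyldimethylsilyl)oxy)benzaldehyde | CC(C)(C)[Si](C)(C)Oc1ccc(C=O)cc1 | starting material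
17 | 4-((tert-butyldimethylsilyl)oxy)benzoic acid | CC(C)(C)[Si](C)(C)Oc1ccc(cc1)C(O)=O | intermediate
18 | (1R,3R,3aS,4S,8aR)-1-((tert-butyldimethylsilyl)oxy)-3-hydroxy-3-isopropyl-6,8a-dimethyl-1,2,3,3a,4,5,8,8a-octahydroazulen-4-yl 4-((tert-butyldimethylsilyl)oxy)benzoate | CC1=CC[C@@]2(C)[C@H](O[Si](C)(C)C(C)(C)C)C[C@@](O)(C(C)C)[C@@H]2[C@@H](OC(=O)c2ccc(O[Si](C)(C)C(C)(C)C)cc2)C1 | intermediate
19 | (1R,3R,3aS,4S,8aR)-1,3-dihydroxy-3-isopropyl-6,8a-dimethyl-1,2,3,3a,4,5,8,8a-octahydroazulen-4-yl 4-hydroxybenzoate | CC1=CC[C@@]2(C)[C@H](O)C[C@@](O)(C(C)C)[C@@H]2[C@@H](OC(=O)c2ccc(O)cc2)C1 | target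

## Step count and risks

Total step count: 15. Longest linear sequence: 14 steps (steps 1–12, 14 and 15, from 1 to 19); step 13 is a one‑step branch.

Steps most likely to fail:

1. Step 10. The hot cyclopropane may rearrange on the wrong face of the cyclopentene (loss of control at C8a), or be diverted into hydrogen‑shift and ring‑opening pathways before the boat transition state, which is crowded by the inward methyl group, is reached. Fallback, setting out from 8 and returning at 14: allylmagnesium bromide (CH2=CHCH2MgBr, THF, −78 °C) should give the allyl carbinol F1. KH and 18‑crown‑6 in THF should then trigger the anionic oxy‑Cope rearrangement, a [3,3] shift that needs no cyclopropane. It moves the allyl group to the methyl‑bearing ring carbon on the face anti to the silyloxy group and, after cold buffered protonation, should give the allyl aldehyde F2. Methallylmagnesium chloride (CH2=C(CH3)CH2MgCl) then gives the methallyl carbinol F3, and Dess–Martin periodinane the dienyl ketone F4. Ring‑closing metathesis with the second‑generation Grubbs catalyst (H2IMes)(PCy3)Cl2Ru=CHPh closes the seven‑membered ring at C6=C7, still as the last ring, and gives 14.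

2. Step 11. The equilibration at C3a may settle on the cis ring fusion, or the basic methanol may open the β‑hydroxy ketone by retro‑aldol cleavage or dehydrate it. Fallback, setting out from 13 and returning at 14: MeLi (THF, −20 °C) should cleave only the enol silyl ether and give the lithium enolate regiospecifically. Quenching at −78 °C with the bulky proton donor 2,6‑di‑tert‑butylphenol should protonate C3a kinetically on the face opposite the angular methyl and the tertiary silyloxy group, giving the silyl‑protected trans ketone F5. PPTS in MeOH then removes the tertiary trimethylsilyl group without base and gives 14.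

3. Step 12. Protonation of the reduced ketone may occur from both faces and give the C4 epimers together. Fallback, setting out from 14 and returning at 18: K[(s-Bu)3BH] (THF, −78 °C) should attack the ketone from the open face only and give the axial C4‑epimeric diol F6. Mitsunobu esterification of F6 with acid 17 (PPh3, diisopropyl azodicarboxylate, toluene) inverts C4 and forms the ester in the same operation, giving 18.

Further compounds
F1 | step 10 | (1R,4R)-4-((tert-butyldimethylsilyl)oxy)-2-(1-hydroxybut-3-en-1-yl)-1-isopropyl-3-methylcyclopent-2-en-1-ol (carbinol epimers) | CC1=C(C(O)CC=C)[C@](O)(C(C)C)C[C@H]1O[Si](C)(C)C(C)(C)C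
F2 | step 10 | 2-allyl-3-((tert-butyldimethylsilyl)oxy)-5-hydroxy-5-isopropyl-2-methylcyclopentane-1-carbaldehyde (allyl anti to the silyloxy group; formyl trans to allyl and cis to the tertiary hydroxyl) | C=CC[C@@]1(C)[C@H](O[Si](C)(C)C(C)(C)C)C[C@@](O)(C(C)C)[C@@H]1C=O
F3 | step 10 | 1-(2-allyl-3-((tert-butyldimethylsilyl)oxy)-5-hydroxy-5-isopropyl-2-methylcyclopentyl)-3-methylbut-3-en-1-ol (ring configuration as F2; carbinol epimers) | C=CC[C@@]1(C)[C@H](O[Si](C)(C)C(C)(C)C)C[C@@](O)(C(C)C)[C@@H]1C(O)CC(C)=C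
F4 | step 10 | 1-(2-allyl-3-((tert-butyldimethylsilyl)oxy)-5-hydroxy-5-isopropyl-2-methylcyclopentyl)-3-methylbut-3-en-1-one (ring configuration as F2) | C=CC[C@@]1(C)[C@H](O[Si](C)(C)C(C)(C)C)C[C@@](O)(C(C)C)[C@@H]1C(=O)CC(C)=C
F5 | step 11 | (1R,3R,3aR,8aR)-1-((tert-butyldimethylsilyl)oxy)-3-isopropyl-6,8a-dimethyl-3-((trimethylsilyl)oxy)-2,3,3a,5,8,8a-hexahydroazulen-4(1H)-one | CC1=CC[C@@]2(C)[C@H](O[Si](C)(C)C(C)(C)C)C[C@@](O[Si](C)(C)C)(C(C)C)[C@@H]2C(=O)C1
F6 | step 12 | (1R,3R,3aS,4R,8aR)-1-((tert-butyldimethylsilyl)oxy)-3-isopropyl-6,8a-dimethyl-1,2,3,3a,4,5,8,8a-octahydroazulene-3,4-diol (C4 epimer of 15) | CC1=CC[C@@]2(C)[C@H](O[Si](C)(C)C(C)(C)C)C[C@@](O)(C(C)C)[C@@H]2[C@H](O)C1
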